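The numbers in the tables are calculated from invented constants, noise included.

Slow opening of substrate is the nearly constant part of these flasks: at 0.667 min, open intermediate plus target read 24.8% in west, 24.9% in south and 25.1% in north, although north starts with half the substrate. That early sum can therefore be frozen in percent.

| flask | substrate | partner | remark | time |
|---|---|---|---|---|
| west | 0.020 M | 0.042 M (fed, over 6.0 s) | run made earlier; the fed solution adds 0.50 times the starting volume |  |
| south | 0.020 M | 0.066 M (fed, over 6.0 s) | run made earlier; the fed solution adds 0.50 times the starting volume |  |
| north | 0.010 M | 0.030 M (fed, over 6.0 s) | run made earlier; the fed solution adds 0.50 times the starting volume |  |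
| flask | 0.020 M | 0.0300 M (fed, over 6.0 s) | the fed solution adds 0.50 times the starting volume | 2.5 min |

- west (time / min: open intermediate / %, target / %): 0.333: 14.2, 0.1; 0.667: 22.0, 2.8; 1.33: 24.3, 11.9; 2.50: 17.0, 21.7
- south (time / min: open intermediate / %, target / %): 0.333: 13.4, 0.6; 0.667: 20.5, 4.4; 1.33: 19.5, 17.1; 2.50: 10.6, 25.1
- north (time / min: open intermediate / %, target / %): 0.333: 13.7, 0.7; 0.667: 22.5, 2.6; 1.33: 27.3, 9.8; 2.50: 21.0, 20.2

(readings scatter by 0.3 percentage points)

- when, up to 2.5 min, the flask holds most open intermediate
- the amount of open intermediate, in percent of the substrate charged, at that time

- amounts are per litre of the starting volume; all of the dose is in the solution fed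
- the analysis behind the earlier runs scatters by 0.3 percentage points, standard deviation

Later the runs part, and the measure set beside them is c(partner), the charge spread over starting volume plus feed: 0.0200 M in north, 0.0280 M in west and 0.0440 M in south. At 2.5 min the readings fall in that order, 21.0%, 17.0% and 10.6%. West and south share the substrate charge of the flask, so they give the partner sensitivity, the fall in the logarithm of percent open intermediate at 2.5 min per unit of c(partner): 29.5 M⁻¹.

The flask has twice the substrate of north, but its c(partner) is 0.0200 M, level with north. Because the two levels match, the flask should follow north, whose highest reading is 27.3% at 1.33 min. From west, the sensitivity carries the flask to 21.5% at 2.5 min.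

The forecast stands slightly higher and later, at 27.8% and 1.35 min, since the “profile should therefore track north”. The flask gives 27.6% at 1.33 min.

    partner → second intermediate (k = 0.0123 s⁻¹)
    substrate + open intermediate → side product (k = 0.0771 M⁻¹ s⁻¹)
    substrate ⇌ open intermediate (K = 1.39, k = 0.00832 s⁻¹)
    open intermediate + second intermediate → target (k = 1.03 M⁻¹ s⁻¹)
    target → over-reaction product (k = 0.0124 s⁻¹)

At 2.5 min the flask holds 22.5% open intermediate, beside the 21.5% reckoned. The neighbouring flask, with 0.012 M partner and all else held, has c(partner) of 0.00800 M, so the same sensitivity carries west to 30.7%. That neighbour holds 35.2%, more than reckoned. Its target stands at 9.34%, against 18.2% in the flask at the same time.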